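## Retrosynthetic overview

1. Target 14 ⇐ Claisen/Cope relay of a C4–O-prenyl vinylogous ester (prenyl travels O → C3a → C7, setting C7 from C5 and C2) ⇐ enol 11 + prenol.
2. 11 ⇐ palladium-catalysed, ligand-controlled O→C prenyl transfer within aryl prenyl ether 10 (dearomatisation, sets C5).
3. 10 ⇐ C–O ring closure: acylphenol-directed asymmetric epoxidation of the Z-olefin of 8, then invertive 5-exo opening by the phenoxide (dihydrofuran ring and both side-chain stereocentres).
4. 8 ⇐ O-prenylation of 6 ⇐ C-nerylation of acylphloroglucinol 3 ⇐ acylation of 2-methylphloroglucinol 1.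
5. Ring order: benzene ring bought; dihydrofuran ring closed in step 5; carbocycle dearomatised in two stages (steps 6 and 7).

Locants: phenyl numbering (acyl carbon = C1) for 3, 6, 8, 9; benzofuran numbering (O1, C2, C3, C3a, C4–C7, C7a) for 10–14; the side-chain carbinol carbon is C2′.

In steps 5 and 6, the ligand antipodes that deliver the faces stated are chosen by trial, from the observed sense of induction.

## Route

Step 1
Reactants: 1 2-methylphloroglucinol; 2 isobutyryl chloride
Product: 3 2-methyl-1-(2,4,6-trihydroxy-3-methylphenyl)propan-1-one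
Conditions: AlCl3 (3.5 equiv), PhNO2, 65 °C; aq HCl work-up
Reagents that add atoms: none
Why: Friedel–Crafts C-acylation of a phloroglucinol; the two free ring positions of 1 are equivalent, so a single regioisomer forms and no stereocentre is involved.

Step 2
Reactants: 4 nerol
Product: 5 neryl bromide
Conditions: PBr3 (0.4 equiv), Et2O, −10 °C
Reagents that add atoms: phosphorus tribromide, BrP(Br)Br
Why: SN2 bromination of a primary allylic alcohol through its phosphite ester; at low temperature the Z-olefin is kept and no allylic transposition occurs.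

Step 3
Reactants: 3 acylphloroglucinol; 5 neryl bromide
Product: 6 C-neryl acylphloroglucinol
Conditions: 5 (0.9 equiv), 5% aq KOH, 0 °C
Reagents that add atoms: none
Why: Phenolate C-alkylation (SN2) at the only unsubstituted ring carbon; the aqueous medium favours C- over O-alkylation and the Z-geometry of the allyl unit is retained.

Step 4
Reactants: 6 C-neryl acylphloroglucinol; 7 prenol
Product: 8 4-O-prenyl ether
Conditions: PPh3, DIAD, THF, 0 °C → rt
Reagents that add atoms: none
Why: Mitsunobu etherification; the 4-OH (para to the ketone) is the most acidic and the only non-chelated phenol, so it alone is O-alkylated and C-alkylation is avoided.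

Step 5
Reactants: 8 4-O-prenyl ether
Product: 10 dihydrobenzofuran prenyl ether, via epoxide 9 (not isolated)
Conditions: Hf(OtBu)4 (10 mol%), N,N′-(trans-cyclohexane-1,2-diyl)bis(N-hydroxy-2,2-diphenylacetamide) (12 mol%, the antipode that gives the (2R,3S)-epoxide), cumene hydroperoxide (1.1 equiv), 4 Å MS, PhMe, 0 °C; then K2CO3 (0.2 equiv), MeOH, rt
Reagents that add atoms: cumene hydroperoxide, CC(C)(OO)c1ccccc1
Why: Proposed new method: the phenol that is ortho to both the ketone and the neryl chain is meant to bind tetravalent hafnium together with the ketone oxygen as a six-membered O,O-chelate inside the chiral bishydroxamate pocket, so that the hafnium-bound cumyl peroxide reaches only the neighbouring bishomoallylic Z-olefin (not the distal or O-prenyl olefins) and only one π-face, giving the (2R,3S)-cis-epoxide 9; catalytic base then lets the same phenoxide open the epoxide 5-exo-tet at the CH carbon with inversion (the 4-OH is masked as its prenyl ether and the other phenol cannot reach), which forms the dihydrofuran C–O bond and fixes C2 (S) and C2′ (S); the closest known reactions are the group-4-metal/bishydroxamic acid epoxidation of homo- and bishomoallylic alcohols and the racemic VO(acac)2/tBuOOH epoxidation–cyclisation of 2-allylphenols, whereas an acylphenol chelate as directing group for an asymmetric epoxidation has not been shown.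

Step 6
Reactants: 10 dihydrobenzofuran prenyl ether
Product: 11 C5-prenylated enol (2S,5R)
Conditions: Pd2(dba)3 (2.5 mol%), DACH-phenyl Trost ligand (7.5 mol%) of the enantiomeric series that gives the 5R enol, degassed PhMe, 40 °C
Reagents that add atoms: none
Why: Tsuji–Trost asymmetric allylic dearomatisation with the substrate's own aryl prenyl ether as π-allyl source: zerovalent palladium ionises the C4–O-prenyl bond (an acyl-stabilised phenoxide leaves, as in palladium-mediated O-deallylation) and the phenoxide attacks the unsubstituted terminus of the π-prenyl ligand through C5, the ortho carbon whose alkylation keeps the hydrogen-bonded 6-OH/7-acyl enone intact (the bond fixation that also steers Claisen shifts of chelated 4-allyloxy-2-hydroxyaryl ketones), so C5 rather than C3a is prenylated and the chiral pocket selects the ring face to set C5 (R) under catalyst control.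

Step 7
Reactants: 11 C5-prenylated enol; 7 prenol
Product: 14 target CNP0250451.1, via O-prenyl vinylogous ester 12 (not isolated), via 3a-reverse-prenyl dione 13 (not isolated)
Conditions: PPh3, DIAD, PhMe, 0 °C → rt; then 120 °C (sealed tube)
Reagents that add atoms: none
Why: Mitsunobu O-alkylation of the vinylogous acid at the unchelated, less hindered C4 oxygen gives 12; on heating, a Claisen [3,3] shift delivers the prenyl unit to C3a (the only terminus, since C5 is quaternary) on the face anti to both the C5-prenyl group and the C2 side chain, and a suprafacial Cope [3,3] shift across C3a–C7a=C7 relays it to C7 as a normal prenyl group on the same face, which sets C7 (S) trans to the C5-prenyl group and is driven by C=O formation and relief of the vicinal quaternary congestion in 13.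

## Compound list

1 | 2-methylbenzene-1,3,5-triol (2-methylphloroglucinol) | Cc1c(O)cc(O)cc1O | starting material
2 | 2-methylpropanoyl chloride (isobutyryl chloride) | CC(C)C(Cl)=O | starting material
3 | 2-methyl-1-(2,4,6-trihydroxy-3-methylphenyl)propan-1-one | CC(C)C(=O)c1c(O)cc(O)c(C)c1O | intermediate
4 | nerol, (2Z)-3,7-dimethylocta-2,6-dien-1-ol | CC(C)=CCC/C(C)=C\CO | starting material
5 | neryl bromide, (2Z)-1-bromo-3,7-dimethylocta-2,6-diene | CC(C)=CCC/C(C)=C\CBr | intermediate
6 | 1-{3-[(2Z)-3,7-dimethylocta-2,6-dien-1-yl]-2,4,6-trihydroxy-5-methylphenyl}-2-methylpropan-1-one | CC(C)C(=O)c1c(O)c(C)c(O)c(C/C=C(C)\CCC=C(C)C)c1O | intermediate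
7 | prenol, 3-methylbut-2-en-1-ol | CC(C)=CCO | starting material
8 | 1-{3-[(2Z)-3,7-dimethylocta-2,6-dien-1-yl]-2,6-dihydroxy-5-methyl-4-[(3-methylbut-2-en-1-yl)oxy]phenyl}-2-methylpropan-1-one | CC(C)C(=O)c1c(O)c(C)c(OCC=C(C)C)c(C/C=C(C)\CCC=C(C)C)c1O | intermediate
9 | 1-{2,6-dihydroxy-3-methyl-5-{[(2R,3S)-3-methyl-3-(4-methylpent-3-en-1-yl)oxiran-2-yl]methyl}-4-[(3-methylbut-2-en-1-yl)oxy]phenyl}-2-methylpropan-1-one | CC(C)C(=O)c1c(O)c(C)c(OCC=C(C)C)c(C[C@H]2O[C@@]2(C)CCC=C(C)C)c1O | intermediate (not isolated)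
10 | 1-{(2S)-6-hydroxy-2-[(2S)-2-hydroxy-6-methylhept-5-en-2-yl]-5-methyl-4-[(3-methylbut-2-en-1-yl)oxy]-2,3-dihydro-1-benzofuran-7-yl}-2-methylpropan-1-one | CC(C)=CCC[C@](C)(O)[C@@H]1Cc2c(O1)c(C(=O)C(C)C)c(O)c(C)c2OCC=C(C)C | intermediate
11 | (2S,5R)-6-hydroxy-2-[(2S)-2-hydroxy-6-methylhept-5-en-2-yl]-5-methyl-5-(3-methylbut-2-en-1-yl)-7-(2-methylpropanoyl)-2,3-dihydro-1-benzofuran-4(5H)-one | CC(C)=CCC[C@](C)(O)[C@@H]1CC2=C(O1)C(C(=O)C(C)C)=C(O)[C@@](C)(CC=C(C)C)C2=O | intermediate
12 | (2S,5S)-2-[(2S)-2-hydroxy-6-methylhept-5-en-2-yl]-5-methyl-5-(3-methylbut-2-en-1-yl)-4-[(3-methylbut-2-en-1-yl)oxy]-7-(2-methylpropanoyl)-2,3-dihydro-1-benzofuran-6(5H)-one | CC(C)=CCC[C@](C)(O)[C@@H]1CC2=C(OCC=C(C)C)[C@](C)(CC=C(C)C)C(=O)C(C(=O)C(C)C)=C2O1 | intermediate (not isolated)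
13 | (2S,3aR,5S)-2-[(2S)-2-hydroxy-6-methylhept-5-en-2-yl]-5-methyl-3a-(2-methylbut-3-en-2-yl)-5-(3-methylbut-2-en-1-yl)-7-(2-methylpropanoyl)-3,3a-dihydro-1-benzofuran-4,6(2H,5H)-dione | CC(C)=CCC[C@](C)(O)[C@@H]1C[C@]2(C(C)(C)C=C)C(=O)[C@](C)(CC=C(C)C)C(=O)C(C(=O)C(C)C)=C2O1 | intermediate (not isolated)
14 | (2S,5S,7S)-2-[(2S)-2-hydroxy-6-methylhept-5-en-2-yl]-5-methyl-5,7-bis(3-methylbut-2-en-1-yl)-7-(2-methylpropanoyl)-2,3-dihydro-1-benzofuran-4,6(5H,7H)-dione (CNP0250451.1) | CC(C)=CCC[C@](C)(O)[C@@H]1CC2=C(O1)[C@@](CC=C(C)C)(C(=O)C(C)C)C(=O)[C@@](C)(CC=C(C)C)C2=O | target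

## Step count and risk

Total steps: 7. Longest linear sequence: 6 (1 → 3 → 6 → 8 → 10 → 11 → 14); step 2 is a one-step side branch.

The three steps most likely to fail:

**Step 5 (the proposed new step).** Risks are poor turnover of the hafnium chelate, epoxidation of the wrong olefin, low ee, oxidation of the electron-rich ring, or Lewis-acid-induced 6-endo closure to a chromanol. The fallback sets out from 8 and gives up catalyst control. VO(acac)2 (5 mol%)/tBuOOH in CH2Cl2 at 0 °C, the known phenol-directed epoxidation of 2-allylphenols, followed by K2CO3/MeOH, gives the racemic cis-epoxide, that is 9 together with the enantiomeric (2S,3R)-epoxide F1. This closes to racemic product, that is 10 together with the enantiomeric (2R,2′R)-dihydrobenzofuran F2. Acylation of the 6-OH with (1S)-camphanic chloride (Et3N, DMAP, CH2Cl2) gives two diastereomeric esters, the camphanate of 10 F3 and the camphanate of the enantiomer F4, which are separated by chromatography or crystallisation. Methanolysis of F3 (K2CO3, MeOH) returns to the route at 10.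

**Step 6.** Risks are alkylation at C3a instead of C5, low face selectivity, or reversible ionisation eroding the C5 configuration. The fallback sets out from 10. Pd(PPh3)4 (cat.) with morpholine in THF removes the O-prenyl group to give the 4,6-diphenol F5. A non-asymmetric, base-mediated dearomative C-prenylation with prenyl bromide (aq KOH, 0 °C, the classical lupulone-type alkylation) then gives 11 together with its (5S)-epimer F6. These are diastereomers, because the side-chain centres are already fixed, and are separated by chromatography. The fallback comes back to the route at 11.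

**Step 7.** Risks are Mitsunobu alkylation at the wrong oxygen, a sluggish Claisen shift that must form two adjacent quaternary carbons, or weak face selectivity. The fallback sets out from 10 and reverses the order of the two ring alkylations. Heating 10 (PhNEt2, 160–180 °C) effects the classical aromatic para-Claisen (Claisen then Cope) rearrangement, which carries the prenyl group from O4 to the acyl-bearing para carbon C7. It gives the cross-conjugated (7S)-dienone F7 and its (7R)-epimer F8 with little face control; they are separated by HPLC. F7 is then C-prenylated with prenyl methyl carbonate and Pd(PPh3)4 in THF (Tsuji–Trost alkylation of a 2-methyl-1,3-diketone-type enol). Only C5 is nucleophilic once C7 is quaternary, and the electrophile enters anti to the C7-prenyl group. The fallback comes back to the route at 14.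

## Further compounds

F1 | step 5 | 1-{2,6-dihydroxy-3-methyl-5-{[(2S,3R)-3-methyl-3-(4-methylpent-3-en-1-yl)oxiran-2-yl]methyl}-4-[(3-methylbut-2-en-1-yl)oxy]phenyl}-2-methylpropan-1-one (enantiomer of 9) | CC(C)C(=O)c1c(O)c(C)c(OCC=C(C)C)c(C[C@@H]2O[C@]2(C)CCC=C(C)C)c1O
F2 | step 5 | 1-{(2R)-6-hydroxy-2-[(2R)-2-hydroxy-6-methylhept-5-en-2-yl]-5-methyl-4-[(3-methylbut-2-en-1-yl)oxy]-2,3-dihydro-1-benzofuran-7-yl}-2-methylpropan-1-one (enantiomer of 10) | CC(C)=CCC[C@@](C)(O)[C@H]1Cc2c(O1)c(C(=O)C(C)C)c(O)c(C)c2OCC=C(C)C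
F3 | step 5 | (2S)-2-[(2S)-2-hydroxy-6-methylhept-5-en-2-yl]-5-methyl-4-[(3-methylbut-2-en-1-yl)oxy]-7-(2-methylpropanoyl)-2,3-dihydro-1-benzofuran-6-yl (1S,4R)-4,7,7-trimethyl-3-oxo-2-oxabicyclo[2.2.1]heptane-1-carboxylate | CC(C)=CCC[C@](C)(O)[C@@H]1Cc2c(O1)c(C(=O)C(C)C)c(OC(=O)[C@@]34CC[C@@](C)(C(=O)O3)C4(C)C)c(C)c2OCC=C(C)C
F4 | step 5 | (2R)-2-[(2R)-2-hydroxy-6-methylhept-5-en-2-yl]-5-methyl-4-[(3-methylbut-2-en-1-yl)oxy]-7-(2-methylpropanoyl)-2,3-dihydro-1-benzofuran-6-yl (1S,4R)-4,7,7-trimethyl-3-oxo-2-oxabicyclo[2.2.1]heptane-1-carboxylate | CC(C)=CCC[C@@](C)(O)[C@H]1Cc2c(O1)c(C(=O)C(C)C)c(OC(=O)[C@@]34CC[C@@](C)(C(=O)O3)C4(C)C)c(C)c2OCC=C(C)C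
F5 | step 6 | 1-{(2S)-4,6-dihydroxy-2-[(2S)-2-hydroxy-6-methylhept-5-en-2-yl]-5-methyl-2,3-dihydro-1-benzofuran-7-yl}-2-methylpropan-1-one | CC(C)=CCC[C@](C)(O)[C@@H]1Cc2c(O1)c(C(=O)C(C)C)c(O)c(C)c2O
F6 | step 6 | (2S,5S)-6-hydroxy-2-[(2S)-2-hydroxy-6-methylhept-5-en-2-yl]-5-methyl-5-(3-methylbut-2-en-1-yl)-7-(2-methylpropanoyl)-2,3-dihydro-1-benzofuran-4(5H)-one (C5 epimer of 11) | CC(C)=CCC[C@](C)(O)[C@@H]1CC2=C(O1)C(C(=O)C(C)C)=C(O)[C@](C)(CC=C(C)C)C2=O
F7 | step 7 | (2S,7S)-6-hydroxy-2-[(2S)-2-hydroxy-6-methylhept-5-en-2-yl]-5-methyl-7-(3-methylbut-2-en-1-yl)-7-(2-methylpropanoyl)-2,3-dihydro-1-benzofuran-4(7H)-one | CC(C)=CCC[C@](C)(O)[C@@H]1CC2=C(O1)[C@@](CC=C(C)C)(C(=O)C(C)C)C(O)=C(C)C2=O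
F8 | step 7 | (2S,7R)-6-hydroxy-2-[(2S)-2-hydroxy-6-methylhept-5-en-2-yl]-5-methyl-7-(3-methylbut-2-en-1-yl)-7-(2-methylpropanoyl)-2,3-dihydro-1-benzofuran-4(7H)-one (C7 epimer of F7) | CC(C)=CCC[C@](C)(O)[C@@H]1CC2=C(O1)[C@](CC=C(C)C)(C(=O)C(C)C)C(O)=C(C)C2=O
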